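The readings stem from a simulated flask on assumed constants; noise was put on by code.

The unit we count in is the turnover, n, the natural logarithm of electrophile charged over electrophile left, so that reacted part and n convert directly.

| setting | Friday's | Thursday's | autumn | winter |
|---|---|---|---|---|
| electrophile | 1 M | 1 M | 1.0 M | 1.0 M |
| nucleophile | 1.3 M | 2.9 M | 1.10 M | 2.20 M |
| protic impurity | 1 M | 1 M | 1.00 M | 1.00 M |
| remark | run made earlier | run made earlier |  |  |
| time |  |  | 4.0 min | 4.0 min |

- Friday's (time / min: electrophile / %, target / %): 0.200: 76.7, 19.7; 0.667: 67.4, 25.0; 1.00: 66.2, 25.4; 1.50: 65.6, 25.9; 2.50: 65.0, 26.2; 3.00: 64.5, 26.2; 4.00: 64.4, 26.5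
- Thursday's (time / min: electrophile / %, target / %): 0.333: 42.9, 31.6; 0.500: 36.2, 31.5; 0.667: 32.6, 31.6; 1.00: 28.3, 29.4; 1.50: 26.3, 28.1; 2.50: 24.9, 27.7; 4.00: 23.6, 27.4

(standard deviation of a reading: 0.3 percentage points)



* part of the electrophile that has reacted at the end, autumn
* part of the electrophile that has reacted at the end, winter
* what raising the concentration of nucleophile from its lowest to its highest value here does to the part of the electrophile that has reacted (changes below 5 percentage points count as none) (it rises / no change / it falls)

At 4.00 min, Friday's run stands at 0.440 turnovers and Thursday's at 1.44. By 1.00 min, Friday's run had 93.7% of its turnovers and Thursday's 87.4%, so we leave the clock out of our reckoning.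

We suppose that the nucleophile is shared out and fold the charges into one number, which is 0.650 for Friday's run: the supply number x, the nucleophile charged per mole of electrophile plus protic impurity charged. For Thursday's run x is 1.45, and n rising as a power of x gives the exponent 1.48. One number may not be enough: two runs give that exponent and test nothing, and both held the sum in x at 2.00 M.

Autumn has x = 0.550, so n = 0.344 and 29.1% reacted. Winter has x = 1.10, so n = 0.959 and 61.7% reacted.

The forecast says 29% (24% to 33%) for autumn and 62% (56% to 67%) for winter, and it rises: “Conversion clearly rises with nucleophile charge”.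

The flask gives 30.3% for autumn and 58.9% for winter; it rises, by 29 percentage points.

    electrophile + nucleophile → acid set free + target (k = 0.0290 L mol⁻¹ s⁻¹)
    nucleophile + acid set free ⇌ protonated nucleophile, settled at all times (K = 2000 L mol⁻¹)
    nucleophile + target → over-reaction product (k = 0.0380 L mol⁻¹ s⁻¹)
    nucleophile + protic impurity → quenched reagent (k = 0.0530 L mol⁻¹ s⁻¹)
    crystals ⇌ acid set free, rate k5*(cs5 - [acid set free]) while solid is left; crystals form when [acid set free] > cs5 (solubility = 0.440 M, k = 0.990 s⁻¹)

Take winter with 2.5 M of protic impurity in place of 1.00 M. Its x is 0.629, against 1.10 in winter, so n = 0.419 and we reckon 34.2% reacted. This neighbour gives 37.2%. Nucleophile, the limiting reagent, stands at 0.087% of its charge at the end, less than the 63% of the electrophile, and over-reaction product holds 9.99% of the electrophile charged.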